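The runs were computed for substances that don't exist, noise included.

**Clearing time.** Product appears at 4.32 mM/h in the larch run, read between 0.417 h and 1.50 h. By the first of these times larch has lost 5.06 mM of starting material that is not product, close to the protic impurity's 4.00 mM plus the free catalyst's 0.96 mM. We count the impurity's share as lost and the catalyst's as lent, so we reckon a ceiling of 80.0% of the starting material, the limiting reagent. The usable charge divided by that product rate is the clearing time 3.70 h.

the same everywhere: free catalyst 0.96 mM

| charge | starting material | reagent | protic impurity | remark | time |
|---|---|---|---|---|---|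
| larch | 0.020 M | 0.024 M | 4 mM | run made earlier |  |
| birch | 0.030 M | 0.024 M | 4 mM | run made earlier |  |
| south | 0.020 M | 0.0240 M | 4.00 mM | one stirred flow tank at steady state, fed with the mixture as stated, mean residence time 3.0 h |  |
| north-west | 0.020 M (fed, over 3.00 h) | 0.0240 M | 4.00 mM | all but starting material at the start; starting material goes in evenly over 3.00 h, the run ends at 3.0 h | 3.0 h |
| south-west | 0.020 M | 0.0240 M (fed, over 3.00 h) | 4.00 mM | all but reagent at the start; reagent goes in evenly over 3.00 h, the run ends at 3.0 h | 3.0 h |
| east | 0.020 M | 0.0240 M | 4.00 mM | everything together in a closed stirred flask, run for 3.0 h | 3.0 h |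

larch run (percent of the starting material charged)

| time / h | product / % | starting material / % |
|---|---|---|
| 0.417 | 10.8 | 63.9 |
| 0.833 | 19.9 | 54.7 |
| 1.33 | 30.5 | 45.6 |
| 1.50 | 34.2 | 43.0 |
| 2.00 | 42.2 | 33.6 |
| 2.50 | 47.1 | 26.6 |
| 3.00 | 54.9 | 24.0 |

birch run (percent of the starting material charged)

| time / min | product / % | starting material / % |
|---|---|---|
| 1.00 | 1.5 | 94.7 |
| 3.00 | 0.5 | 91.4 |
| 5.00 | 0 | 86.5 |
| 8.00 | 2.3 | 84.0 |
| 10.0 | 3.0 | 83.2 |
| 15.0 | 4.2 | 79.8 |
| 20.0 | 7.3 | 77.7 |

(scatter of a reading: 1 percentage point)

- the stated concentrations are those of everything mixed, before any reaction; amounts are the same in each set-up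
- the feed brings no volume worth counting
- the earlier runs were made in a closed, stirred flask

- the set-up with the highest amount of product at the outlet or at the end, in percent of the starting material put in ("none" if the first two lie within 2 percentage points) (south / north-west / south-west / east / none)
- amount of product at the outlet or at the end, in percent of the starting material put in, south
- amount of product at the outlet or at the end, in percent of the starting material put in, north-west
- amount of product at the outlet or at the end, in percent of the starting material put in, south-west
- amount of product at the outlet or at the end, in percent of the starting material put in, east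

**Two times.** The 3.0 h allowed is 0.811 of the clearing time, so we expect no set-up to reach the ceiling, and each yield to follow the rate it keeps. East repeats the larch recipe, so the last larch reading, 54.9%, stands for it. A feed or an outflow keeps a partner below its charge, so we rank east first.

**The forecast.** It gives east 54%, south 42%, north-west 38% and south-west 31%, with east best, and cautions: “That reagent order is poorly established, because reagent was never varied”.

**The result.** East gives 54.3%, south 42.4%, north-west 35.2% and south-west 26.8%, so east leads.

    catalyst intermediate C ⇌ catalyst intermediate D (K = 0.550, k = 1.10 /min)
    starting material + free catalyst → catalyst intermediate A (k = 44.0 /M/min)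
    starting material + protic impurity → quenched substrate (k = 7.20 /M/min)
    catalyst intermediate A ⇌ catalyst intermediate B (K = 1.50, k = 110 /min)
    catalyst intermediate D → free catalyst + product (k = 1.00 /min)
    2 free catalyst ⇌ resting dimer, settled at all times (K = 3200 /M)
    reagent + catalyst intermediate B ⇌ catalyst intermediate C (K = 93.0 /M, k = 60.0 /M/min)
    2 catalyst intermediate B → spent catalyst (k = 31.0 /M/min)

**What ran.** In east, starting material met protic impurity and free catalyst, with half-lives by those steps alone of 0.40 h and 0.27 h at charged concentrations, while catalyst intermediate C turned to catalyst intermediate D at a forward half-life of 0.63 min; at 3.0 h, 22.7% of the starting material still stood. East's lead goes in a longer run: at 30.0 h, 8.11 clearing times, east holds 78.2%, north-west 78.4% and south-west 76.6%, within the 2 percentage points margin and below our reckoned ceiling of 80.0%.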